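Its constants come from no measurement; the run is a simulation.

The amounts are the same in each set-up, so count everything as a fraction of the starting-material charge; what differs is when the reagents meet.

    starting material + by-product ⇌ idle adduct, settled at all times (K1 = 9200 /M)
    coupling partner + bis adduct → tris adduct + by-product (k2 = 0.988 /M/s)
    starting material + coupling partner → first product + by-product (k3 = 0.480 /M/s)
    coupling partner + first product → bis adduct + by-product (k4 = 0.257 /M/s)

| flask | starting material | coupling partner | remark | time |
|---|---|---|---|---|
| Friday's | 0.010 M | 4.00 equiv | a single well-mixed tank run continuously and read at steady state, 10 min in it on average |  |
| Thursday's | 0.010 M | 4.00 equiv (fed, over 8.00 min) | all but coupling partner at the start; coupling partner goes in evenly over 8.00 min, the run ends at 10 min | 10 min |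
| Monday's | 0.010 M (fed, over 8.00 min) | 4.00 equiv | a stirred flask in which starting material is dosed at a steady rate over 8.00 min without added volume, worked up at 10 min | 10 min |
| Saturday's | 0.010 M | 4.00 equiv | everything together in a closed stirred flask, run for 10 min | 10 min |

- by-product is meant together with its idle adduct
- the stated concentrations are those of everything mixed, before any reaction; amounts are the same in each set-up
- the feed brings no volume worth counting
- run time (Thursday's): 10 min

* order of the set-ups by the amount of tris adduct at the outlet or at the end, in percent of the starting material put in, highest first (Friday's / Thursday's / Monday's / Saturday's)
* amount of tris adduct at the outlet or at the end, in percent of the starting material put in, Friday's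
* amount of tris adduct at the outlet or at the end, in percent of the starting material put in, Thursday's
* amount of tris adduct at the outlet or at the end, in percent of the starting material put in, Monday's
* amount of tris adduct at the outlet or at the end, in percent of the starting material put in, Saturday's

Follow Saturday's through the rate of the first coupling, starting material to first product. At the start it is 1.15 /min, in fractions of the charge. At that rate the half-life of starting material, with coupling partner as charged, is 0.603 min, shorter than the 1.1 min of first product by its own next coupling, so by-product first appears at nearer one per conversion than 3.

Besides the use of the reactants there is product inhibition. Divide the unconverted starting material, free plus idle, by its free part, and time drops out. This ratio is the brake: one plus p times the equilibrium constant of the idle adduct times the charge, 92.0, where p is free by-product as a fraction of the charge. Because 92.0 is far above one, the brake bites once by-product made passes the unconverted share. That happens at a quarter converted with 3 by-products each, or at half with one each.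

Now take Saturday's at half converted with its couplings finished, so that p is 1.00:

| What slows the first coupling | Factor |
|---|---|
| Unconverted share | 2.00 |
| Coupling partner | 1.60 |
| Brake | 93.0 |

Together these make 298, leaving 0.00387 /min, and 10 min at that rate comes to 3.87% of the charge. My reckoning therefore puts Saturday's tris adduct somewhat below half, and it goes no further.

The forecast gives 47% for Saturday's, 41% for Thursday's, 34% for Monday's and 25.5% for Friday's, ranked Saturday's > Thursday's > Monday's > Friday's. Its ground is this: “each run largely stalls once by-product outruns free starting material”.

The simulation gives 46.6% for Saturday's, 39.9% for Thursday's, 29.9% for Monday's and 25.3% for Friday's, ranked Saturday's > Thursday's > Monday's > Friday's. Saturday's ends with 0.592% of its charge as free starting material, and with at most 51.5% unconverted, which makes the brake at most 87.0. Friday's tank holds 5.47% first product, 1.35% bis adduct and 25.3% tris adduct. Its unconverted share is therefore 67.9% and its by-product made 84.1%; idle adduct is counted within that unconverted share, so p is at least 16.3% and Friday's brake at least 16.0.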